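6 questions stand here: the leader and its amount in each of 3 flasks, epsilon, eta and alpha, read at 2.5 min, 4.0 min and 6.0 min.

| flask | starting material | coupling partner | remark | time |
|---|---|---|---|---|
| birch | 2.8 M | 0.70 equiv | run made earlier |  |
| epsilon | 2.0 M | 0.700 equiv |  | 2.5 min |
| eta | 2.0 M | 0.700 equiv |  | 4.0 min |
| alpha | 2.0 M | 0.700 equiv |  | 6.0 min |

birch run (percent of the starting material charged)

| time / s | starting material / % | product / % | intermediate B / % | intermediate A / % |
|---|---|---|---|---|
| 25.0 | 74 | 3 | 0 | 24 |
| 50.0 | 53 | 3 | 0 | 41 |
| 60.0 | 49 | 3 | 0 | 46 |
| 90.0 | 35 | 9 | 2 | 53 |

(scatter of a reading: 1.5 percentage points)

- which of these there is most of at the end, counted by the starting material in it, epsilon (intermediate B / starting material / intermediate A / product)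
- which of these there is most of at the end, counted by the starting material in it, eta (intermediate B / starting material / intermediate A / product)
- which of these there is most of at the end, counted by the starting material in it, alpha (intermediate B / starting material / intermediate A / product)
- final amount of the leader among these, as a percentage of the starting material charged, in epsilon
- final amount of the leader among these, as a percentage of the starting material charged, in eta
- final amount of the leader among these, as a percentage of the starting material charged, in alpha



I build the flask one process at a time, starting with the main step. In the birch run the starting material falls as a first-order decay, and its last reading gives 0.0117 /s. This step by itself puts 82.6%, 93.9% and 98.5% into intermediate A in epsilon, eta and alpha.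

Next comes the loss of intermediate A. I take it to need the coupling partner. At the last birch reading, product and intermediate B together hold 11.0%. I divide this by the time integral of the intermediate A readings and by the charged c(coupling partner), which gives 0.00185 /M/s. I call this reading the passage constant: the rate of leaving per c(intermediate A) and per c(coupling partner). At the charged 1.40 M it acts as a pseudo-first-order loss of 0.00259 /s, slower than the main step. Two consecutive steps then leave 64.8%, 61.2% and 48.7%.

But the coupling partner is being spent, so I put that answer back in, counting two partners per passage, one to reach intermediate B and one to go on to product; the birch readings do not show the partner, so this count is my assumption. The mean c(coupling partner) becomes 1.04 M, 0.746 M and 0.403 M. The second round gives intermediate A at 68.9%, 74.5% and 80.1%. In alpha the two rounds lie far apart, so I put the mean of the two answers back in for each flask. That makes the mean c(coupling partner) 1.08 M, 0.879 M and 0.717 M, and the third round gives intermediate A at 68.4%, 71.6% and 68.3%. In alpha that is more than everything else together, so I commit to intermediate A as leader in each flask.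

The forecast names intermediate A at 58%, intermediate A at 51% and product at 54%, on the ground “So A leads in epsilon and eta, and product leads in alpha.”

The flasks give intermediate A at 65.4%, intermediate A at 67.8% and intermediate A at 66.4%.

    starting material → intermediate A (k = 0.0120 /s)
    coupling partner + intermediate A → intermediate B (k = 0.00250 /M/s)
    coupling partner + intermediate B ⇌ intermediate C (K = 0.340 /M, k = 0.00270 /M/s)
    coupling partner + intermediate B → product (k = 0.0450 /M/s)

The neighbouring flask is alpha with 0.280 equiv of coupling partner, and I run the passage constant through it the same way. The first round, at the charged partner, leaves 73.9% of intermediate A. That answer puts the mean c(coupling partner) at 0.0686 M, and the second round gives 95.1%. The mean of the two answers puts it at 0.280 M, and the third round gives 85.3%, against 68.3% for alpha. The neighbouring flask holds 84.1% of intermediate A, with 11% of its charged coupling partner still there.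

The earlier runs and the new flask were generated by integration with made-up constants, and the scatter is random.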